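**Retrosynthetic overview**

1. Enabling feature: in the pyrrole ring, the edge N1–C2(CO2Me)=C3(indolyl) is the enamine of a (5-bromoindol-3-yl)pyruvic ester. The edge C4–C5 (C4 carrying the second indol-3-yl, C5 an unsubstituted CH bonded to N1) is a two-carbon dialdehyde unit. Keto ester, glyoxal monoacetal, indole C–H and NH3 together already stand at the oxidation level of the aromatic ring.
2. Key disconnection: pyrrole C4–indole C3. It is made by Friedel–Crafts (Yonemitsu-type) attack of 5-bromoindole on C4 of an alkylidene pyruvate generated in the flask from the keto ester and 2,2-dimethoxyacetaldehyde. The same pot then closes N1–C2 and N1–C5 with ammonia (Paal–Knorr) and aromatises.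
3. The keto ester comes from its oxime, and the oxime from 5-bromoindole and methyl bromopyruvate oxime by conjugate addition to a nitrosoalkene (first indole C3–CH2 bond).
4. Order of rings: both indole rings are bought intact as 5-bromoindole; the pyrrole is the only ring made, and it is made last.
5. No palladium, no oxidant, no protecting group: both aryl bromides and all three N–H groups pass through untouched.

Key step: step 4

Remark: methyl bromopyruvate, 5-bromoindole and 2,2-dimethoxyacetaldehyde (aqueous solution) are taken as commercial; oxime geometry (drawn with the hydroxyl anti to the ester), the alkene geometry of the alkylidene intermediate and the configuration of the transient sp3 centres have no bearing on the outcome.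

**Route**

Step 1
Reactants: 1 methyl 3-bromo-2-oxopropanoate (methyl bromopyruvate)
Product: 2 methyl (Z)-3-bromo-2-(hydroxyimino)propanoate
Conditions: NH2OH·HCl, MeOH–CHCl3 (1:1), rt
Reagents that add atoms: hydroxylamine hydrochloride, NO.Cl
Why: Oxime formation (carbonyl condensation) at the highly electrophilic ketone of the α-keto ester should be fast under these base-free conditions, which leave the primary bromide untouched.

Step 2
Reactants: 2 methyl (Z)-3-bromo-2-(hydroxyimino)propanoate; 3 5-bromo-1H-indole
Product: 5 methyl (E)-3-(5-bromo-1H-indol-3-yl)-2-(hydroxyimino)propanoate, via methyl 2-nitrosoacrylate 4 (not isolated)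
Conditions: Na2CO3 (powder), CH2Cl2, rt, slow addition of 2 to an excess of 3
Reagents that add atoms: none
Why: Base-induced 1,4-elimination of HBr from 2 gives the transient nitrosoalkene 4, which C3 of the unprotected indole attacks at the CH2 terminus (conjugate addition of indoles to nitrosoalkenes, the standard entry to α-oximino-β-indolylpropanoates).

Step 3
Reactants: 5 methyl (E)-3-(5-bromo-1H-indol-3-yl)-2-(hydroxyimino)propanoate
Product: 7 methyl 3-(5-bromo-1H-indol-3-yl)-2-oxopropanoate, via N–H ketimine 6 (not isolated)
Conditions: TiCl3 (aq. HCl solution), NaOAc buffer, THF–H2O, 0 °C to rt, N2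
Reagents that add atoms: water, O
Why: Reductive deoximation, in which trivalent titanium cleaves the N–O bond by two single-electron transfers to the ketimine 6 and the buffered aqueous medium hydrolyses it to the keto ester (expected mainly as its conjugated enol), should spare the aryl bromide and the ester.

Step 4
Reactants: 7 methyl 3-(5-bromo-1H-indol-3-yl)-2-oxopropanoate; 3 5-bromo-1H-indole; 8 2,2-dimethoxyacetaldehyde
Product: 12 methyl 3,4-bis(5-bromo-1H-indol-3-yl)-1H-pyrrole-2-carboxylate, via alkylidene pyruvate 9 (not isolated), via keto acetal 10 (not isolated), via methoxypyrroline 11 (not isolated)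
Conditions: (i) 8 (60 wt % in H2O), D,L-proline (cat.), MeCN, rt to 40 °C; (ii) NH4OAc (excess), AcOH, 80 °C; one pot
Reagents that add atoms: ammonium acetate, [NH4+].CC(=O)[O-]
Why: Proposed new method: proline mediates Knoevenagel condensation of the enolised C3–H of 7 with the free aldehyde of 8 (amine catalysis avoids a free β-hydroxy ketone that could lactonise) to give 9, whose C4 is the β-carbon of a 1,2-dicarbonyl Michael acceptor, and C3 of 3 adds there in a Friedel–Crafts conjugate addition to forge the C4–indole bond and give 10 (if 3 meets the aldehyde first, the resulting 3-alkylideneindoleninium ion is captured by the enol of 7 and the same adduct 10 forms). In the second stage ammonia condenses at the C2 ketone (N1–C2 bond), hot acetic acid opens the acetal, the enamine nitrogen closes onto the C5 oxocarbenium ion in a 5-exo-trig cyclisation (N1–C5 bond) to give 11, and loss of methanol aromatises the ring, which is a Paal–Knorr closure of a masked 1,4-keto aldehyde. The closest known reaction types are the Yonemitsu trimolecular condensation of an indole, an aldehyde and a C–H acid and the three-component pyrrole syntheses from arylglyoxals, enaminones and indoles, in which the nucleophile also ends at the pyrrole β-carbon that was the aldehyde carbon; what has not been shown is an arylpyruvic ester as the C–H acid in a sequence telescoped with ring closure. The sp3 centres created at C3/C4 of 10 and C4/C5 of 11 arise without control and are erased on aromatisation, and the target has no stereocentre. The selectivity needed is entry of the indole at C4 and not at C5 or C2: C5 stays a dimethyl acetal that is inert under the near-neutral first stage and is unmasked only after 10 has formed, while 1,2-addition at the hindered, enolised C2 ketone is reversible and only the 1,4-adduct is drained by irreversible aromatisation. The whole operation is redox-neutral and free of palladium, so both aryl bromides and the free N–H groups are safe.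

**Compound list**

1 | methyl 3-bromo-2-oxopropanoate (methyl bromopyruvate) | COC(=O)C(=O)CBr | starting material
2 | methyl (Z)-3-bromo-2-(hydroxyimino)propanoate | BrC/C(C(=O)OC)=N\O | intermediate
3 | 5-bromo-1H-indole | Brc1ccc2[nH]ccc2c1 | starting material
4 | methyl 2-nitrosoprop-2-enoate (methyl 2-nitrosoacrylate) | C=C(N=O)C(=O)OC | intermediate
5 | methyl (E)-3-(5-bromo-1H-indol-3-yl)-2-(hydroxyimino)propanoate | COC(=O)/C(Cc1c[nH]c2ccc(Br)cc12)=N/O | intermediate
6 | methyl 3-(5-bromo-1H-indol-3-yl)-2-iminopropanoate | COC(=O)C(=N)Cc1c[nH]c2ccc(Br)cc12 | intermediate
7 | methyl 3-(5-bromo-1H-indol-3-yl)-2-oxopropanoate | COC(=O)C(=O)Cc1c[nH]c2ccc(Br)cc12 | intermediate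
8 | 2,2-dimethoxyacetaldehyde | COC(OC)C=O | starting material
9 | methyl 3-(5-bromo-1H-indol-3-yl)-5,5-dimethoxy-2-oxopent-3-enoate (alkene geometry not defined) | COC(=O)C(=O)C(=CC(OC)OC)c1c[nH]c2ccc(Br)cc12 | intermediate
10 | methyl 3,4-bis(5-bromo-1H-indol-3-yl)-5,5-dimethoxy-2-oxopentanoate (mixture of racemic diastereomers) | COC(=O)C(=O)C(c1c[nH]c2ccc(Br)cc12)C(C(OC)OC)c1c[nH]c2ccc(Br)cc12 | intermediate
11 | methyl 3,4-bis(5-bromo-1H-indol-3-yl)-5-methoxy-4,5-dihydro-1H-pyrrole-2-carboxylate (mixture of racemic diastereomers) | COC(=O)C1=C(c2c[nH]c3ccc(Br)cc23)C(c2c[nH]c3ccc(Br)cc23)C(OC)N1 | intermediate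
12 | methyl 3,4-bis(5-bromo-1H-indol-3-yl)-1H-pyrrole-2-carboxylate | COC(=O)c1[nH]cc(-c2c[nH]c3ccc(Br)cc23)c1-c1c[nH]c2ccc(Br)cc12 | target

**Totals**

Total step count: 4. Longest linear sequence: 4 steps (1 → 2 → 5 → 7 → 12).

**Steps most likely to fail**

Step 4 (Proposed new method). The deactivated 5-bromoindole may add to 9 too slowly. Then 8 may be lost to double indolylation, or 7 to aldol self-condensation. The acetal may also be opened in the hot second stage before the C4–indole bond exists, so that the indole enters at C5 and ring closure gives the 3,5-regioisomer. The fallback uses known chemistry, sets out from 3 and 8 and comes back to the route at 10. The indole–C4 bond is made first and stored as a sulfone: acid-catalysed three-component condensation of 3, 8 and p-toluenesulfinic acid (cat. p-TsOH, EtOAc, rt) should give racemic 5-bromo-3-[2,2-dimethoxy-1-(4-methylphenylsulfonyl)ethyl]-1H-indole F1. Treatment of F1 with 7 and KF/Al2O3 (basic) in CH2Cl2 eliminates sulfinate to the 3-alkylideneindolenine, which takes up the enolate of 7 in a Michael addition (the established use of 3-(1-arylsulfonylalkyl)indoles) to give 10, now isolated. NH4OAc in AcOH at 80 °C (Paal–Knorr) then converts 10 by way of 11 into 12.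

Step 3. The activated α-imino or α-keto ester may be reduced further or reductively dimerised by trivalent titanium, and the enolisable keto ester may undergo aldol self-condensation during the aqueous work-up. The fallback sets out from 3, comes back at 7 and bypasses the oxime. InBr3-catalysed Friedel–Crafts opening of methyl oxirane-2-carboxylate at its CH2 terminus by C3 of 3 (CH2Cl2, rt) should give racemic methyl 3-(5-bromo-1H-indol-3-yl)-2-hydroxypropanoate F2. Parikh–Doering oxidation of the secondary alcohol (SO3·pyridine, DMSO, Et3N, 0 °C) should then give 7 under non-aqueous, non-reducing conditions.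

Step 2. The short-lived nitrosoalkene 4 may oligomerise faster than the electron-poor indole captures it, and N-alkylation or double alkylation may compete. The fallback sets out from 3 and comes back at 5. Mannich reaction of 3 with CH2O and Me2NH in AcOH should give 1-(5-bromo-1H-indol-3-yl)-N,N-dimethylmethanamine F3 (5-bromogramine). Alkylation of methyl nitroacetate with it (toluene, reflux, N2 stream; elimination–addition through the 3-methyleneindolenine) should give racemic methyl 3-(5-bromo-1H-indol-3-yl)-2-nitropropanoate F4. Partial reduction of the secondary nitro group with SnCl2/PhSH/Et3N (MeCN, rt) is expected to stop at the oxime 5.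

**Further compounds**

F1 | step 4 | 5-bromo-3-[2,2-dimethoxy-1-(4-methylphenylsulfonyl)ethyl]-1H-indole (racemic) | COC(OC)C(c1c[nH]c2ccc(Br)cc12)S(=O)(=O)c1ccc(C)cc1
F2 | step 3 | methyl 3-(5-bromo-1H-indol-3-yl)-2-hydroxypropanoate (racemic) | COC(=O)C(O)Cc1c[nH]c2ccc(Br)cc12
F3 | step 2 | 1-(5-bromo-1H-indol-3-yl)-N,N-dimethylmethanamine (5-bromogramine) | CN(C)Cc1c[nH]c2ccc(Br)cc12
F4 | step 2 | methyl 3-(5-bromo-1H-indol-3-yl)-2-nitropropanoate (racemic) | COC(=O)C(Cc1c[nH]c2ccc(Br)cc12)[N+](=O)[O-]
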